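Late in the delta run, which is the asked flask followed up to 6.00 h, substrate keeps going while target barely climbs, so the useful question is how the lost substrate divides.

| setting | delta | flask |
|---|---|---|
| substrate | 0.050 M | 0.050 M |
| gas phase | 6 mM (held) | 6.0 mM (held) |
| catalyst | 2.4 mM | 2.4 mM |
| remark | the very flask that is asked about, followed so far |  |
| time |  | 15 h |

delta run (percent of the substrate charged)

| time / h | target / % | substrate / % |
|---|---|---|
| 0.833 | 0.2 | 96.5 |
| 1.50 | 1.4 | 92.3 |
| 2.50 | 1.5 | 85.1 |
| 3.00 | 1.9 | 82.1 |
| 4.00 | 2.4 | 75.2 |
| 5.00 | 2.2 | 69.6 |
| 6.00 | 2.9 | 62.8 |

(each reading ± 0.3 percentage points)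

- the target standing at 15 h, as a percentage of the substrate charged
- the change that raises the amount of target at 15 h, in percent of the substrate charged most ("none" if none brings more than 2 percentage points) (north-west / south-west / north-east / none)
- amount of target at 15 h, in percent of the substrate charged, after south-west

- north-west: doubling the amount of catalyst, all else as stated
- south-west: doubling the saturation concentration of gas phase, all else as stated
- north-east: doubling the transfer coefficient of the gas phase, all else as stated

Each step that consumes substrate also takes one dissolved gas. In the ratio of the two rates, substrate and dissolved gas therefore cancel, leaving the constants and the free catalyst. At 6.00 h the delta run holds 2.9% target, and the rest of the lost substrate is uncatalysed product: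

S = target / uncatalysed product = 0.0845

This reading is the selectivity factor, target made per uncatalysed product made. It gives the target share of lost substrate, 7.80%.

From 1.50 h to 6.00 h I treat the fall of substrate as a constant fraction per hour, a pseudo-first-order estimate. My own reckoning carries this forward:

k = 0.0856 h⁻¹

substrate at 15 h = 29.1%

target = lost substrate × target share = 5.53%

If the free fraction of catalyst holds, doubling catalyst doubles S and gives 10.3%. More gas, whether south-west doubles its saturation concentration or north-east its transfer coefficient, feeds both steps alike and can bind catalyst as idle complex, so I expect no gain in S. Even the whole charge consumed at share 7.80% gives less than that, so I choose north-west.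

The forecast gave 4.8% (3.9% to 6.2%), north-west and 4.2% after south-west (2.9% to 6.2%), holding that “Doubling catalyst should nearly double target”.

The flask gives 5.49%. The best change is north-west, worth 5.1 percentage points, and south-west gives 4.25%.

    dissolved gas + catalyst ⇌ idle complex, settled at all times (K = 470 M⁻¹)
    gas phase ⇌ dissolved gas, rate k2*(csat - [dissolved gas]) (kL = 1.80 h⁻¹)
    substrate + dissolved gas + catalyst → catalyst + target (k = 1900 M⁻² h⁻¹)
    substrate + dissolved gas → uncatalysed product (k = 19.0 M⁻¹ h⁻¹)

At 15.0 h the flask's factor stands at 0.0802, with 70.9% of its catalyst as idle complex. That binding costs target: the run without it reaches 15.2% instead of 5.49%. The neighbour charged with 0.0060 M catalyst keeps 29.1% of it free at 15.0 h, as the flask keeps 29.1% at that time, so S scales with the charge to 0.211. With 24% substrate left, that gives 13.3% target. The computed neighbour holds 13.0%.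

The earlier runs and the new flask come from a simulation from invented constants; the scatter is artificial.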